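## The problem

Ardisiphenol C 11 is a tetrasubstituted benzene with no stereocentre. Numbering the ring from the acetate (a numbering kept for every compound below), C1 bears OAc, C2 the (8Z,11Z)-heptadeca-8,11-dien-1-yl chain (carbons primed), C4 and C6 free hydroxyls, and C3 and C5 hydrogen. The chain is held by one aryl–primary alkyl bond, C2–C1', and it is linoleic acid less its carboxyl carbon, so both cis alkenes can be bought. Nothing in the molecule can control their geometry; it can only be lost, by hydrogenation, strong base, or radicals that abstract the doubly allylic hydrogens at C10' or add reversibly to the alkenes. The real difficulty is the oxygen pattern: only the most hindered oxygen, O1 between the chain and O6, is acylated, so acetylation of the triol cannot be selective, and once O6 is free the acetyl group can migrate to it or be cleaved by base, fluoride or nucleophiles. The aryl acetate, the skipped diene and the oxidisable electron-rich ring together exclude harsh acid, base, hydride and hydrogen late in the route. The opening comes from removing the acetate in thought: the remaining 5-alkylresorcinol has a mirror plane through C2 and C5, so C1 and C3 are equivalent, each ortho to the chain, ortho to one oxygen and para to the other. A C–H oxygenation directed para to oxygen therefore has a single product and needs no differentiation of the phenols.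

## Retrosynthesis

**11 from 10.** The last cut removes only the two O–CH2 bonds of the methoxymethyl ethers on O4 and O6 of acetate 10. Methoxymethyl is chosen because a Lewis acid with a soft nucleophile cleaves it in minutes at 0 °C. Methyl ethers would need a boron trihalide, benzyl ethers hydrogen, and silyl ethers fluoride, which makes the O6 phenoxide next to the acetate. The forward step must free two phenols without moving or cleaving the acetyl group and without touching the diene.

**10 from 8 and 9.** The C1–O bond is cut, giving the symmetric diether 8 and acetate, supplied as potassium acetate 9. The neighbouring cut, O1–acyl, would require a C1 oxygen carried and told apart from O4 and O6 from the start. Cutting C1–O instead removes that problem, because C1 and C3 of 8 are the same position. The precursor loses one substituent and gains a mirror plane. The forward reaction must oxidise the arene and not the chain, send acetate to C1/C3 and not to C5, and stop after one substitution.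

**8 from 2 and 5.** The C2–C1' bond is cut, giving the aryl bromide 2, used as its Grignard reagent 6 and then the diarylzinc 7, and the N-hydroxyphthalimide ester 5 of linoleic acid. Decarboxylative coupling uses the C18 acid as a C17 chain with both Z alkenes in place. A cross-coupling of an 18-carbon electrophile made by reducing the acid would be one carbon too long, and a Wittig assembly would have to build an alkene that can be bought. The forward step needs the primary radical to be captured by the metal faster than it abstracts hydrogen from C10'.

**5 from 3 and 4; 2 from 1.** Ester 5 is the condensation product of linoleic acid 3 and N-hydroxyphthalimide 4. Bromide 2 is the bis(methoxymethyl) ether of 5-bromoresorcinol 1. Both are routine single steps on purchased materials.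

## Roads not taken

Alternative 1: ynone Diels–Alder benzannulation with the acetyl group as a latent acetate.

The ring itself is cut at C2–C3 and C6–C1. The ynone (12Z,15Z)-henicosa-12,15-dien-3-yn-2-one A2 would react with the diene 1-methoxy-1,3-bis(trimethylsilyloxy)buta-1,3-diene A3 in a polarised cycloaddition. The nucleophilic CH2 terminus of A3 bonds to the chain-bearing β-carbon of A2 and the ketene-acetal terminus to the α-carbon. Loss of the methoxy and silyl groups would aromatise the adduct to the acetophenone 1-{2-[(8Z,11Z)-heptadeca-8,11-dien-1-yl]-4,6-dihydroxyphenyl}ethan-1-one A1 .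

- Merits: the route is convergent, and the polarity of A2 and A3 places all four substituents, so no site selectivity on a preformed ring is needed. In this respect it is better than the chosen plan.
- Weak points: compound A1 has a C1–C bond where the target has C1–O. A Baeyer–Villiger oxidation must follow, and peracids epoxidise cis-dialkyl alkenes faster than they oxidise a hydrogen-bonded ortho-hydroxyaryl ketone. The phenols of A1 must be masked before that oxidation and released after it, so the end-game of the chosen route returns with extra steps. Ynone A2 needs three or four steps from linoleic acid 3 and is a sluggish β-alkyl dienophile for the acid-sensitive diene A3 .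
- Comparison: about eight steps against five. Against the secure regiochemistry of A1 the chosen plan offers a shorter sequence and an oxidation whose selectivity can be set by the electrode potential and does not compete with the diene for a peracid.

Alternative 2: carbene benzannulation that leaves only the hindered phenol free.

The ring is cut at C4–C5, C6–C1 and C1–C2, with C1 arriving as a carbonyl ligand. The Cr(CO)5 alkenyl(alkoxy)carbene complex pentacarbonyl{(2E,11Z,14Z)-1-[(4-methoxybenzyl)oxy]icosa-2,11,14-trien-1-ylidene}chromium A5 and the ynol ether tert-butoxyethyne A6 would combine near 45 °C in a Dötz benzannulation. The alkyne A6 and one carbonyl ligand of A5 are inserted. The product would be 2-tert-butoxy-6-[(8Z,11Z)-heptadeca-8,11-dien-1-yl]-4-[(4-methoxybenzyl)oxy]phenol A4 .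

- Merits: the hindered C1 hydroxyl is the only free one in A4 , so acetylation is unambiguous, and the benzannulation is a well-studied reaction. On both counts it is stronger than the chosen plan, which relies on symmetry and a less tested C–H functionalisation.
- Weak points: complex A5 needs chain extension of linoleic acid 3 to an E-alkenyl metal, formation of the acylmetalate and its O-alkylation with a benzylic group, which is not an easy alkylation. Chromium is stoichiometric. Alkyne A6 is a sensitive reagent that has to be prepared, and insertion of an alkoxyalkyne such as A6 is less secure in its regiochemistry than that of an alkylalkyne. Phenol A4 is a hydroquinone monoether that oxidises readily to a quinone on decomplexation. The acid that removes tert-butyl and 4-methoxybenzyl from the acetate of A4 releases cations that can alkylate the ring or the diene.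
- Comparison: seven or eight steps against five. The chosen plan offers brevity, no stoichiometric transition metal, and a fallback of known reactions for its one uncertain step.

Alternative 3: decarboxylative coupling on a fully oxygenated ring.

The cut is C2–C1', as in step 3 of the chosen route, but made as the key step on a ring that already carries all three oxygens. Ester 5 would couple with [2-(methoxymethoxy)-3,5-bis(triisopropylsilyloxy)phenyl]zinc chloride A8 under NiCl2·glyme and 4,4'-di-tert-butyl-2,2'-bipyridine with decarboxylation. The product would be 1-[(8Z,11Z)-heptadeca-8,11-dien-1-yl]-2-(methoxymethoxy)-3,5-bis(triisopropylsilyloxy)benzene A7 . From A7 the acetal would be removed, the C1 phenol acetylated and the two silyl ethers cleaved.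

- Merits: every reaction type has precedent, and the three oxygens of A7 are fixed before the chain arrives. This road is the more reliable one.
- Weak points: zinc reagent A8 comes from an aryl halide with three differentiated oxygens in a 1,2,3,5 pattern, which costs several protection steps. The coupling that gives A7 takes place at an ortho-substituted aryl metal. The final fluoride desilylation makes the O6 phenoxide beside the aryl acetate and invites acyl migration or loss.
- Comparison: the chosen plan forms the same C2–C1' bond on a symmetric arene and installs the third oxygen late. It gives up some of the certainty of the road through A7 for three or four fewer steps, a non-basic final step, and a known-chemistry fallback that ends in the same intermediate 10.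

Key step: step 4

Assumption: the electrolysis of step 4 is run in an undivided cell, so hydrogen evolution at the cathode returns the acetate consumed at the anode and the net change is 8 + acetic acid → 10 + H2. Compounds 1, 3, 4 and 9 are taken as purchased.

## Route

**Step 1**
Reactants: 1 5-bromoresorcinol
Product: 2 1-bromo-3,5-bis(methoxymethoxy)benzene
Conditions: MOMCl, i-Pr2NEt, CH2Cl2, 0 °C → rt
Reagents that add atoms: chloromethyl methyl ether, COCCl
Why: O-alkylation of both phenols by the reactive chloromethyl ether with a hindered amine base is the standard methoxymethyl protection; the aryl bromide is inert.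

**Step 2**
Reactants: 3 linoleic acid; 4 N-hydroxyphthalimide
Product: 5 1,3-dioxoisoindolin-2-yl (9Z,12Z)-octadeca-9,12-dienoate
Conditions: DIC, DMAP (cat.), CH2Cl2, rt, Ar, dark
Reagents that add atoms: none
Why: Carbodiimide (Steglich-type) esterification gives the redox-active ester under neutral conditions that leave the skipped diene alone; argon and a slight excess of 3 keep free 4 from promoting autoxidation at the doubly allylic C11 of the acid.

**Step 3**
Reactants: 2 1-bromo-3,5-bis(methoxymethoxy)benzene; 5 1,3-dioxoisoindolin-2-yl (9Z,12Z)-octadeca-9,12-dienoate
Product: 8 1-[(8Z,11Z)-heptadeca-8,11-dien-1-yl]-3,5-bis(methoxymethoxy)benzene, via [3,5-bis(methoxymethoxy)phenyl]magnesium bromide 6 (not isolated), via bis[3,5-bis(methoxymethoxy)phenyl]zinc 7 (not isolated)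
Conditions: 2, Mg, LiCl, THF, rt; ZnCl2 (0.5 equiv), THF, 0 °C; then 5, Fe(acac)3 (20 mol%), 1,2-bis(diphenylphosphino)benzene (24 mol%), THF–toluene, 0 °C → rt
Reagents that add atoms: magnesium, [Mg] (held only in 6); zinc chloride, Cl[Zn]Cl (zinc held only in 7)
Why: Magnesium insertion and transmetalation give the diarylzinc, which enters an iron-catalysed decarboxylative Negishi-type coupling of redox-active esters, a reaction whose scope includes primary alkyl esters. Electron transfer to 5 releases CO2 and phthalimide anion, and the primary C17 radical should be captured at aryl-iron faster than it can reach the remote C8' and C11' alkenes, for which no ring closure of favourable size exists.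

**Step 4**
Reactants: 8 1-[(8Z,11Z)-heptadeca-8,11-dien-1-yl]-3,5-bis(methoxymethoxy)benzene; 9 potassium acetate
Product: 10 2-[(8Z,11Z)-heptadeca-8,11-dien-1-yl]-4,6-bis(methoxymethoxy)phenyl acetate
Conditions: Pt anode, Pt cathode, undivided cell, anode held at the foot of the arene wave (about 1.4 V vs SCE, fixed by voltammetry of 8), KOAc (0.5 M), AcOH–CH2Cl2 (3:1), rt, Ar, charge limited to about 1.5 F/mol (theory 2 F/mol) so that conversion stays partial, 8 recovered
Reagents that add atoms: acetic acid, CC(=O)O (solvent; shares the acetate pool with 9)
Why: Proposed new method: the closest known reaction type is the anodic nuclear acetoxylation of anisole and the dimethoxybenzenes in acetic acid containing acetate, which has not been shown on acetal-protected phenols or beside a skipped diene, and the same electron transfer–chemical step–electron transfer mechanism is expected. The dialkoxyarene of 8 should lose one electron several hundred millivolts below the potentials at which isolated cis-dialkyl alkenes or acetate itself are oxidised, so the radical cation is confined to the ring. In a 1,3-dioxygenated benzene the singly occupied orbital has a node through C2 and C5 and large coefficients at C1 and C3, each para to one oxygen, so acetate should add there and not at C5 between the oxygens. A second electron transfer and loss of the proton from C1 restore the aromatic ring and leave the C1–OAc bond; no ring is closed and no stereocentre is formed. Because C1 and C3 are exchanged by the mirror plane of 8, attack at either gives the same compound 10. Side-chain substitution is disfavoured because the chain sits on the nodal carbon C2, so its benzylic C–H bonds are not acidified in the radical cation, and because a high acetate concentration is known to steer such radical cations to nuclear substitution. The acetoxy group is only a weak donor, so 10 should be no easier to oxidise than 8, and holding the potential at the foot of the wave and stopping before full conversion protects both 10 and the diene. The acetate buffer, renewed at the cathode, keeps the medium too weakly acidic to cleave the methoxymethyl acetals.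

**Step 5**
Reactants: 10 2-[(8Z,11Z)-heptadeca-8,11-dien-1-yl]-4,6-bis(methoxymethoxy)phenyl acetate
Product: 11 ardisiphenol C, 2-[(8Z,11Z)-heptadeca-8,11-dien-1-yl]-4,6-dihydroxyphenyl acetate
Conditions: ZnBr2, n-PrSH, CH2Cl2, 0 °C, 10 min, Ar, dark
Reagents that add atoms: none
Why: Lewis-acid-assisted acetal cleavage with a thiol as soft nucleophile (ZnBr2/propanethiol removal of methoxymethyl ethers): zinc activates each acetal and the thiol takes up the methoxymethyl unit. No base or fluoride is present, so the acetate should stay on O1, and the short, cold, dark, oxygen-free run limits thiyl-radical attack on the Z alkenes.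

## Compound list

1 | 5-bromoresorcinol (5-bromobenzene-1,3-diol) | Oc1cc(O)cc(Br)c1 | starting material
2 | 1-bromo-3,5-bis(methoxymethoxy)benzene | COCOc1cc(OCOC)cc(Br)c1 | intermediate
3 | linoleic acid, (9Z,12Z)-octadeca-9,12-dienoic acid | CCCCC/C=C\C/C=C\CCCCCCCC(=O)O | starting material
4 | N-hydroxyphthalimide | O=C1c2ccccc2C(=O)N1O | starting material
5 | 1,3-dioxoisoindolin-2-yl (9Z,12Z)-octadeca-9,12-dienoate | CCCCC/C=C\C/C=C\CCCCCCCC(=O)ON1C(=O)c2ccccc2C1=O | intermediate
6 | [3,5-bis(methoxymethoxy)phenyl]magnesium bromide | COCOc1cc(OCOC)cc([Mg]Br)c1 | intermediate
7 | bis[3,5-bis(methoxymethoxy)phenyl]zinc | COCOc1cc(OCOC)cc([Zn]c2cc(OCOC)cc(OCOC)c2)c1 | intermediate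
8 | 1-[(8Z,11Z)-heptadeca-8,11-dien-1-yl]-3,5-bis(methoxymethoxy)benzene | CCCCC/C=C\C/C=C\CCCCCCCc1cc(OCOC)cc(OCOC)c1 | intermediate
9 | potassium acetate | CC(=O)[O-].[K+] | starting material
10 | 2-[(8Z,11Z)-heptadeca-8,11-dien-1-yl]-4,6-bis(methoxymethoxy)phenyl acetate | CCCCC/C=C\C/C=C\CCCCCCCc1cc(OCOC)cc(OCOC)c1OC(C)=O | intermediate
11 | ardisiphenol C, 2-[(8Z,11Z)-heptadeca-8,11-dien-1-yl]-4,6-dihydroxyphenyl acetate | CCCCC/C=C\C/C=C\CCCCCCCc1cc(O)cc(O)c1OC(C)=O | target

## Step count and least certain steps

Total steps: 5. Longest linear sequence: 4 steps (steps 1, 3, 4, 5 from 1; equally steps 2, 3, 4, 5 from 3).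

**Step 4 (key step, proposed new method).** The most likely failure is loss of chemoselectivity at the anode. The radical cation may shed a methoxymethyl group as its stabilised cation, and the freed phenol would then be oxidised further. Acetate may also add at an oxygen-bearing ring carbon, the product may be over-oxidised as conversion rises, and stray radicals may abstract hydrogen at C10'. Only the rate of acetate capture and the applied potential discriminate between these exits.

The fallback uses known chemistry, sets out from 8 and comes back to the route at 10. Electrophilic bromination of 8 with N-bromosuccinimide in MeCN at 0 °C in the dark goes ortho to the alkyl group and para to oxygen on 5-alkylresorcinol diethers. It should give 2-bromo-1-[(8Z,11Z)-heptadeca-8,11-dien-1-yl]-3,5-bis(methoxymethoxy)benzene F1. Bromine–lithium exchange with n-BuLi in THF at −78 °C would give {2-[(8Z,11Z)-heptadeca-8,11-dien-1-yl]-4,6-bis(methoxymethoxy)phenyl}lithium F2. Trapping with B(OMe)3 would give dimethyl {2-[(8Z,11Z)-heptadeca-8,11-dien-1-yl]-4,6-bis(methoxymethoxy)phenyl}boronate F3. Oxidation in the same flask with H2O2 and aqueous NaOH at 0 °C, which leaves unactivated alkenes alone, would give 2-[(8Z,11Z)-heptadeca-8,11-dien-1-yl]-4,6-bis(methoxymethoxy)phenol F4. Acetylation of that phenol with acetic anhydride, pyridine and catalytic DMAP returns 10.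

**Step 3.** The most likely failure is hydrogen abstraction from the doubly allylic C10' by the primary radical. Low-valent iron may also move the skipped diene into conjugation. Either would reduce the chain or scramble its geometry, and the cause is that the radical is generated in a solution rich in weak C–H bonds.

The fallback avoids radicals, sets out from 2 and comes back to the route at 8. Sonogashira coupling of 2 with purchased oct-7-yn-1-ol (Pd(PPh3)2Cl2, CuI, Et3N, 70 °C) should give 8-[3,5-bis(methoxymethoxy)phenyl]oct-7-yn-1-ol F5. Hydrogenation over palladium on carbon (Pd/C), done before any chain alkene exists, would give 8-[3,5-bis(methoxymethoxy)phenyl]octan-1-ol F6. Oxidation with TEMPO and PhI(OAc)2 would give 8-[3,5-bis(methoxymethoxy)phenyl]octanal F7. Separately, purchased (3Z)-non-3-en-1-ol would be converted with I2, PPh3 and imidazole into (3Z)-1-iodonon-3-ene F8. Heating that iodide with PPh3 in MeCN would give [(3Z)-non-3-en-1-yl](triphenyl)phosphonium iodide F9. Deprotonation with NaN(SiMe3)2 in THF at −78 °C would give [(3Z)-non-3-en-1-ylidene](triphenyl)phosphorane F10. Wittig reaction of this ylide with the aldehyde under kinetic control should form the C8'=C9' alkene as Z, with the C11'=C12' Z alkene carried in from the nonenol, and returns 8.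

**Step 5.** The most likely failures are migration of the acetyl group from O1 to the newly freed O6, its loss by thiolysis, and thiyl-radical Z-to-E isomerisation of the chain. The cause is that a thiol and a Lewis acid meet an activated aryl ester and two cis alkenes.

The fallback changes the mode of unmasking, sets out from 10 and comes back to the route at 11. Me3SiOTf with 2,2'-bipyridyl in MeCN at 0 °C transfers the methoxymethyl units to the bipyridyl and silylates the aryl oxygens. This should give 2-[(8Z,11Z)-heptadeca-8,11-dien-1-yl]-4,6-bis(trimethylsilyloxy)phenyl acetate F11. Adding water then hydrolyses the two aryl silyl ethers at near-neutral pH, without thiol or base, and returns 11.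

## Further compounds

F1 | step 4 | 2-bromo-1-[(8Z,11Z)-heptadeca-8,11-dien-1-yl]-3,5-bis(methoxymethoxy)benzene | CCCCC/C=C\C/C=C\CCCCCCCc1cc(OCOC)cc(OCOC)c1Br
F2 | step 4 | {2-[(8Z,11Z)-heptadeca-8,11-dien-1-yl]-4,6-bis(methoxymethoxy)phenyl}lithium | CCCCC/C=C\C/C=C\CCCCCCCc1cc(OCOC)cc(OCOC)c1[Li]
F3 | step 4 | dimethyl {2-[(8Z,11Z)-heptadeca-8,11-dien-1-yl]-4,6-bis(methoxymethoxy)phenyl}boronate | CCCCC/C=C\C/C=C\CCCCCCCc1cc(OCOC)cc(OCOC)c1B(OC)OC
F4 | step 4 | 2-[(8Z,11Z)-heptadeca-8,11-dien-1-yl]-4,6-bis(methoxymethoxy)phenol | CCCCC/C=C\C/C=C\CCCCCCCc1cc(OCOC)cc(OCOC)c1O
F5 | step 3 | 8-[3,5-bis(methoxymethoxy)phenyl]oct-7-yn-1-ol | COCOc1cc(OCOC)cc(C#CCCCCCCO)c1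
F6 | step 3 | 8-[3,5-bis(methoxymethoxy)phenyl]octan-1-ol | COCOc1cc(OCOC)cc(CCCCCCCCO)c1
F7 | step 3 | 8-[3,5-bis(methoxymethoxy)phenyl]octanal | COCOc1cc(OCOC)cc(CCCCCCCC=O)c1
F8 | step 3 | (3Z)-1-iodonon-3-ene | CCCCC/C=C\CCI
F9 | step 3 | [(3Z)-non-3-en-1-yl](triphenyl)phosphonium iodide | CCCCC/C=C\CC[P+](c1ccccc1)(c1ccccc1)c1ccccc1.[I-]
F10 | step 3 | [(3Z)-non-3-en-1-ylidene](triphenyl)phosphorane | CCCCC/C=C\CC=P(c1ccccc1)(c1ccccc1)c1ccccc1
F11 | step 5 | 2-[(8Z,11Z)-heptadeca-8,11-dien-1-yl]-4,6-bis(trimethylsilyloxy)phenyl acetate | CCCCC/C=C\C/C=C\CCCCCCCc1cc(O[Si](C)(C)C)cc(O[Si](C)(C)C)c1OC(C)=O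
A1 | alternative 1 | 1-{2-[(8Z,11Z)-heptadeca-8,11-dien-1-yl]-4,6-dihydroxyphenyl}ethan-1-one | CCCCC/C=C\C/C=C\CCCCCCCc1cc(O)cc(O)c1C(C)=O
A2 | alternative 1 | (12Z,15Z)-henicosa-12,15-dien-3-yn-2-one | CCCCC/C=C\C/C=C\CCCCCCCC#CC(C)=O
A3 | alternative 1 | 1-methoxy-1,3-bis(trimethylsilyloxy)buta-1,3-diene | COC(O[Si](C)(C)C)=CC(=C)O[Si](C)(C)C
A4 | alternative 2 | 2-tert-butoxy-6-[(8Z,11Z)-heptadeca-8,11-dien-1-yl]-4-[(4-methoxybenzyl)oxy]phenol | CCCCC/C=C\C/C=C\CCCCCCCc1cc(OCc2ccc(OC)cc2)cc(OC(C)(C)C)c1O
A5 | alternative 2 | pentacarbonyl{(2E,11Z,14Z)-1-[(4-methoxybenzyl)oxy]icosa-2,11,14-trien-1-ylidene}chromium | CCCCC/C=C\C/C=C\CCCCCCC/C=C/C(OCc1ccc(OC)cc1)=[Cr](=C=O)(=C=O)(=C=O)(=C=O)=C=O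
A6 | alternative 2 | tert-butoxyethyne | CC(C)(C)OC#C
A7 | alternative 3 | 1-[(8Z,11Z)-heptadeca-8,11-dien-1-yl]-2-(methoxymethoxy)-3,5-bis(triisopropylsilyloxy)benzene | CCCCC/C=C\C/C=C\CCCCCCCc1cc(O[Si](C(C)C)(C(C)C)C(C)C)cc(O[Si](C(C)C)(C(C)C)C(C)C)c1OCOC
A8 | alternative 3 | [2-(methoxymethoxy)-3,5-bis(triisopropylsilyloxy)phenyl]zinc chloride | COCOc1c([Zn]Cl)cc(O[Si](C(C)C)(C(C)C)C(C)C)cc1O[Si](C(C)C)(C(C)C)C(C)C
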